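**Plan**

- Retrosynthesis: the last cut removes three benzyl ethers and the two alkyl ethers peri to the C4 carbonyls (O5-methyl of unit 2, O5-ethyl of unit 1). Ring C of unit 1 (the 7-methoxyflavone joined at C8) is then opened at O1–C2, C2–C3 and C4–C4a to a biaryl phenol, 4-(benzyloxy)benzaldehyde and an acetyl group.
- Ring A of unit 1 is cut at C8a–C8, C7–C6 and C8a–C4a into 3-ethoxycyclobut-2-en-1-one and the 6-(methoxyethynyl)flavone of unit 2; the alkyne–C6 bond of that flavone is cut back to a 6-iodoapigenin ether.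
- Enabling feature: in ring A of unit 1 the biaryl carbon C8 lies between the oxygen-bearing C8a and the methoxy carbon C7, followed by C6–H and an oxygen at C5. A vinylketene and an ynol ether deliver exactly this hydroxyl–substituent–alkoxy sequence, so the C8–C6 biaryl bond is never made by aryl–aryl coupling.
- Forward order: unit 2 (apigenin) is present from the start; ring A of unit 1 arises in step 5, ring C of unit 1 in step 8, and ring B of unit 1 comes in with the aldehyde in step 7.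
- Stereochemistry: the target has no stereocentre; the crowded biaryl axis is not specified in the target and is not controlled.

Key step: step 5

Remark: the target is taken as drawn, without a defined sense of the C8–C6 axis; if the axis proves configurationally stable the product is racemic.

**Route**

Step 1
Reactants: 1 apigenin (5,7-dihydroxy-2-(4-hydroxyphenyl)-4H-chromen-4-one)
Product: 2 7-(benzyloxy)-2-[4-(benzyloxy)phenyl]-5-hydroxy-4H-chromen-4-one
Conditions: BnBr (2.2 equiv), K2CO3, DMF, rt to 40 °C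
Reagents that add atoms: benzyl bromide, BrCc1ccccc1
Why: Williamson etherification in which the acidic, unhindered 7- and 4'-hydroxyls react, while the 5-hydroxyl, hydrogen-bonded to the C4 carbonyl, should stay free under mild carbonate conditions.

Step 2
Reactants: 2 7-(benzyloxy)-2-[4-(benzyloxy)phenyl]-5-hydroxy-4H-chromen-4-one
Product: 3 7-(benzyloxy)-2-[4-(benzyloxy)phenyl]-5-hydroxy-6-iodo-4H-chromen-4-one
Conditions: BnNMe3 ICl2 (1.1 equiv), CaCO3, CH2Cl2–MeOH, rt
Reagents that add atoms: benzyltrimethylammonium dichloroiodate, C[N+](C)(C)Cc1ccccc1.Cl[I-]Cl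
Why: Electrophilic aromatic iodination in which the free 5-hydroxyl directs the iodinating agent to its ortho carbon C6, the selectivity established for 5-hydroxy-7-alkoxyflavones with this reagent, while CaCO3 takes up the HCl.

Step 3
Reactants: 3 7-(benzyloxy)-2-[4-(benzyloxy)phenyl]-5-hydroxy-6-iodo-4H-chromen-4-one
Product: 4 7-(benzyloxy)-2-[4-(benzyloxy)phenyl]-6-iodo-5-methoxy-4H-chromen-4-one
Conditions: MeI (excess), K2CO3, DMF, 50 °C
Reagents that add atoms: iodomethane, CI
Why: Williamson etherification of the chelated 5-hydroxyl, slow but routine in warm DMF; the small methyl group fits between iodine and the carbonyl, keeps this oxygen from adding to the later ynol ether, and sits peri to C4=O so that BCl3 can remove it at the end.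

Step 4
Reactants: 4 7-(benzyloxy)-2-[4-(benzyloxy)phenyl]-6-iodo-5-methoxy-4H-chromen-4-one; 5 2-chloro-1,1-dimethoxyethane
Product: 8 7-(benzyloxy)-2-[4-(benzyloxy)phenyl]-5-methoxy-6-(methoxyethynyl)-4H-chromen-4-one, via lithium methoxyacetylide 6 (not isolated), via methoxyethynylzinc chloride 7 (not isolated)
Conditions: 5 (2 equiv), LiNEt2 (6 equiv, from Et2NH and n-BuLi), THF, 0 °C; ZnCl2 (2.2 equiv), 0 °C; then 4, Pd(PPh3)4 (5 mol %), rt to 50 °C; chromatography on Et3N-deactivated silica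
Reagents that add atoms: none
Why: Negishi coupling in which LiNEt2 strips MeOH and HCl from 5 and deprotonates the methoxyacetylene formed, ZnCl2 gives the zinc acetylide, and zerovalent palladium joins it to the aryl iodide, a known way to aryl ynol ethers from alkoxyethynylzinc chlorides that should tolerate the two ortho ethers because the nucleophile is linear.

Step 5
Reactants: 8 7-(benzyloxy)-2-[4-(benzyloxy)phenyl]-5-methoxy-6-(methoxyethynyl)-4H-chromen-4-one; 9 3-ethoxycyclobut-2-en-1-one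
Product: 14 7-(benzyloxy)-2-[4-(benzyloxy)phenyl]-6-(4-ethoxy-2-hydroxy-6-methoxyphenyl)-5-methoxy-4H-chromen-4-one, via vinylketene 10 (not isolated), via vinylcyclobutenone 11 (not isolated), via dienylketene 12 (not isolated), via cyclohexadienone 13 (not isolated)
Conditions: 9 (2 equiv), toluene, 80 °C then 110 °C, sealed tube, argon
Reagents that add atoms: none
Why: Danheiser benzannulation: four-electron conrotatory opening of 9 gives vinylketene 10, whose ketene C=C adds [2+2] to the electron-rich alkyne of 8 to give 4-vinylcyclobutenone 11, a second four-electron opening gives dienylketene 12, six-electron electrocyclisation gives cyclohexadienone 13, and enolisation should deliver phenol 14. The closest known reaction type is the cyclobutenone–alkoxyalkyne benzannulation to resorcinol monoethers, applied here to an aryl methyl ynol ether. The one new ring, ring A of unit 1, closes by a thermally allowed disrotatory six-electron electrocyclisation of the (3E)-dienylketene that forms C8a–C4a, after the [2+2] event has formed C8a–C8 and C7–C6. No stereocentre remains in the product, since the sp3 carbon of 11 is transient and the biaryl axis is not controlled. The step needs regioselectivity in the [2+2] event, and the methoxy group of 8 secures it by making the aryl-bearing alkyne carbon nucleophilic, so that this carbon bonds to the ketene carbonyl carbon and the flavone ends between the new hydroxyl and the methoxy group, with the ethoxy group of 9 at C5. The methyl ynol ether cannot lose an alkene by retro-ene fragmentation at 110 °C, and the benzyl ethers and chromone of unit 2 are inert to neutral heating.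

Step 6
Reactants: 14 7-(benzyloxy)-2-[4-(benzyloxy)phenyl]-6-(4-ethoxy-2-hydroxy-6-methoxyphenyl)-5-methoxy-4H-chromen-4-one
Product: 16 6-(3-acetyl-4-ethoxy-2-hydroxy-6-methoxyphenyl)-7-(benzyloxy)-2-[4-(benzyloxy)phenyl]-5-methoxy-4H-chromen-4-one, via aryl acetate 15 (not isolated)
Conditions: Ac2O (1.5 equiv), BF3·OEt2 (3 equiv), ClCH2CH2Cl, rt to 50 °C; then aq. NaOAc
Reagents that add atoms: acetic anhydride, CC(=O)OC(C)=O
Why: Friedel–Crafts acylation by way of the aryl acetate (Fries rearrangement), in which boron bound to the phenol oxygen delivers the acetyl group to the only free ortho carbon, C4a, and the chelated ortho-hydroxy ketone is the thermodynamic product, as in the acetylation of 3,5-dimethoxyphenol; the ordinary benzyl ethers and the peri methyl ether of unit 2 should tolerate BF3·OEt2 at this temperature.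

Step 7
Reactants: 16 6-(3-acetyl-4-ethoxy-2-hydroxy-6-methoxyphenyl)-7-(benzyloxy)-2-[4-(benzyloxy)phenyl]-5-methoxy-4H-chromen-4-one; 17 4-(benzyloxy)benzaldehyde
Product: 18 7-(benzyloxy)-2-[4-(benzyloxy)phenyl]-6-(3-{(2E)-3-[4-(benzyloxy)phenyl]prop-2-enoyl}-4-ethoxy-2-hydroxy-6-methoxyphenyl)-5-methoxy-4H-chromen-4-one
Conditions: KOH (50 % aq.), EtOH–THF, rt; dilute HCl work-up
Reagents that add atoms: none
Why: Claisen–Schmidt condensation in which the methyl ketone enolate adds to the non-enolisable aldehyde and the aldol dehydrates to the (E)-enone, standard for 2-hydroxy-4,6-dialkoxyacetophenones.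

Step 8
Reactants: 18 the (E)-chalcone of step 7
Product: 19 7-(benzyloxy)-2-[4-(benzyloxy)phenyl]-6-{2-[4-(benzyloxy)phenyl]-5-ethoxy-7-methoxy-4-oxo-4H-chromen-8-yl}-5-methoxy-4H-chromen-4-one
Conditions: I2 (10 mol %), DMSO, 120–130 °C
Reagents that add atoms: none
Why: Iodine-catalysed oxidative cyclisation of a 2'-hydroxychalcone in DMSO (oxa-Michael closure of O1–C2, then dehydrogenation across C2–C3), in which only the C8a hydroxyl is free next to the enone, so that ring C of unit 1 can close in one sense only.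

Step 9
Reactants: 19 the protected biflavone of step 8
Product: 20 7'-O-methylagathisflavone (8-[5,7-dihydroxy-2-(4-hydroxyphenyl)-4-oxo-4H-chromen-6-yl]-5-hydroxy-2-(4-hydroxyphenyl)-7-methoxy-4H-chromen-4-one)
Conditions: BCl3 (12 equiv), pentamethylbenzene (10 equiv), CH2Cl2, −78 °C to rt; MeOH, then water
Reagents that add atoms: none
Why: Lewis-acid ether cleavage in which BCl3 removes the three benzyl groups as cations that pentamethylbenzene traps and dealkylates the two ethers peri to a C4 carbonyl through six-membered boron chelates, whereas the 7-methoxy group of unit 1 has no neighbouring carbonyl and should stay.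

**Compound list**

1 | apigenin | O=c1cc(-c2ccc(O)cc2)oc2cc(O)cc(O)c12 | starting material
2 | 7-(benzyloxy)-2-[4-(benzyloxy)phenyl]-5-hydroxy-4H-chromen-4-one | O=c1cc(-c2ccc(OCc3ccccc3)cc2)oc2cc(OCc3ccccc3)cc(O)c12 | intermediate
3 | 7-(benzyloxy)-2-[4-(benzyloxy)phenyl]-5-hydroxy-6-iodo-4H-chromen-4-one | O=c1cc(-c2ccc(OCc3ccccc3)cc2)oc2cc(OCc3ccccc3)c(I)c(O)c12 | intermediate
4 | 7-(benzyloxy)-2-[4-(benzyloxy)phenyl]-6-iodo-5-methoxy-4H-chromen-4-one | COc1c(I)c(OCc2ccccc2)cc2oc(-c3ccc(OCc4ccccc4)cc3)cc(=O)c12 | intermediate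
5 | 2-chloro-1,1-dimethoxyethane | COC(CCl)OC | starting material
6 | lithium methoxyacetylide | [Li]C#COC | intermediate
7 | methoxyethynylzinc chloride | COC#C[Zn]Cl | intermediate
8 | 7-(benzyloxy)-2-[4-(benzyloxy)phenyl]-5-methoxy-6-(methoxyethynyl)-4H-chromen-4-one | COC#Cc1c(OCc2ccccc2)cc2oc(-c3ccc(OCc4ccccc4)cc3)cc(=O)c2c1OC | intermediate
9 | 3-ethoxycyclobut-2-en-1-one | CCOC1=CC(=O)C1 | starting material
10 | 3-ethoxybuta-1,3-dien-1-one (vinylketene) | C=C(OCC)C=C=O | intermediate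
11 | 2-aryl-4-(1-ethoxyethenyl)-3-methoxycyclobut-2-en-1-one, racemic (aryl = the chromen-6-yl group of 8) | C=C(OCC)C1C(=O)C(=C1OC)c1c(OCc2ccccc2)cc2oc(-c3ccc(OCc4ccccc4)cc3)cc(=O)c2c1OC | intermediate
12 | (3E)-2-aryl-5-ethoxy-3-methoxyhexa-1,3,5-trien-1-one (dienylketene, same aryl) | C=C(OCC)/C=C(OC)\C(=C=O)c1c(OCc2ccccc2)cc2oc(-c3ccc(OCc4ccccc4)cc3)cc(=O)c2c1OC | intermediate
13 | 2-aryl-5-ethoxy-3-methoxycyclohexa-2,4-dien-1-one (same aryl) | CCOC1=CC(OC)=C(C(=O)C1)c1c(OCc2ccccc2)cc2oc(-c3ccc(OCc4ccccc4)cc3)cc(=O)c2c1OC | intermediate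
14 | 7-(benzyloxy)-2-[4-(benzyloxy)phenyl]-6-(4-ethoxy-2-hydroxy-6-methoxyphenyl)-5-methoxy-4H-chromen-4-one | CCOc1cc(O)c(-c2c(OCc3ccccc3)cc3oc(-c4ccc(OCc5ccccc5)cc4)cc(=O)c3c2OC)c(OC)c1 | intermediate
15 | 2-{7-(benzyloxy)-2-[4-(benzyloxy)phenyl]-5-methoxy-4-oxo-4H-chromen-6-yl}-5-ethoxy-3-methoxyphenyl acetate | CCOc1cc(OC(C)=O)c(-c2c(OCc3ccccc3)cc3oc(-c4ccc(OCc5ccccc5)cc4)cc(=O)c3c2OC)c(OC)c1 | intermediate
16 | 6-(3-acetyl-4-ethoxy-2-hydroxy-6-methoxyphenyl)-7-(benzyloxy)-2-[4-(benzyloxy)phenyl]-5-methoxy-4H-chromen-4-one | CCOc1cc(OC)c(-c2c(OCc3ccccc3)cc3oc(-c4ccc(OCc5ccccc5)cc4)cc(=O)c3c2OC)c(O)c1C(C)=O | intermediate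
17 | 4-(benzyloxy)benzaldehyde | O=Cc1ccc(OCc2ccccc2)cc1 | starting material
18 | 7-(benzyloxy)-2-[4-(benzyloxy)phenyl]-6-(3-{(2E)-3-[4-(benzyloxy)phenyl]prop-2-enoyl}-4-ethoxy-2-hydroxy-6-methoxyphenyl)-5-methoxy-4H-chromen-4-one | CCOc1cc(OC)c(-c2c(OCc3ccccc3)cc3oc(-c4ccc(OCc5ccccc5)cc4)cc(=O)c3c2OC)c(O)c1C(=O)/C=C/c1ccc(OCc2ccccc2)cc1 | intermediate
19 | 7-(benzyloxy)-2-[4-(benzyloxy)phenyl]-6-{2-[4-(benzyloxy)phenyl]-5-ethoxy-7-methoxy-4-oxo-4H-chromen-8-yl}-5-methoxy-4H-chromen-4-one | CCOc1cc(OC)c(-c2c(OCc3ccccc3)cc3oc(-c4ccc(OCc5ccccc5)cc4)cc(=O)c3c2OC)c2oc(-c3ccc(OCc4ccccc4)cc3)cc(=O)c12 | intermediate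
20 | 7'-O-methylagathisflavone | COc1cc(O)c2c(=O)cc(-c3ccc(O)cc3)oc2c1-c1c(O)cc2oc(-c3ccc(O)cc3)cc(=O)c2c1O | target

**Step count and risks**

Total step count: 9. Longest linear sequence: 9 steps, from apigenin 1 to 20.

Steps most likely to fail:

Step 5. The [2+2] addition of the vinylketene to the alkyne carbon that carries the doubly ortho-substituted flavone may be too slow. The ketene would then dimerise or acylate the product phenol, or the cascade would stall before the electrocyclisation. The fallback gives up the annulation for a direct biaryl coupling; it sets out from iodide 4 and comes back to the route at 20.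
- Commercial 1-(2-hydroxy-4,6-dimethoxyphenyl)ethan-1-one would be iodinated ortho to its phenol (BnNMe3 ICl2, CaCO3, CH2Cl2–MeOH) to 1-(2-hydroxy-3-iodo-4,6-dimethoxyphenyl)ethan-1-one F1.
- F1 would be condensed with aldehyde 17 (KOH, EtOH) to (2E)-3-[4-(benzyloxy)phenyl]-1-(2-hydroxy-3-iodo-4,6-dimethoxyphenyl)prop-2-en-1-one F2, and this cyclised (I2, DMSO, 130 °C) to 2-[4-(benzyloxy)phenyl]-8-iodo-5,7-dimethoxy-4H-chromen-4-one F3.
- Miyaura borylation (B2pin2, PdCl2(dppf), KOAc, dioxane, 90 °C) should give 2-[4-(benzyloxy)phenyl]-5,7-dimethoxy-8-(4,4,5,5-tetramethyl-1,3,2-dioxaborolan-2-yl)-4H-chromen-4-one F4.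
- Suzuki–Miyaura coupling of F4 with 4 (Pd(OAc)2, SPhos, K3PO4, toluene–water, 100 °C) should give 7-(benzyloxy)-2-[4-(benzyloxy)phenyl]-6-{2-[4-(benzyloxy)phenyl]-5,7-dimethoxy-4-oxo-4H-chromen-8-yl}-5-methoxy-4H-chromen-4-one F5, which carries a methyl in place of the ethyl ether at O5 of unit 1.
- BCl3 with pentamethylbenzene, as in step 9, should then cleave the three benzyl and the two peri methyl ethers and give 20.

Step 6. The acetyl group may enter para to the phenol, at C6 between the two ether groups, or BF3 may strip or shift benzyl groups. The fallback avoids strong Lewis acid and fixes the ortho position through a magnesium phenoxide; it sets out from 14 and comes back at 19, passing over 16 and 18.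
- Ortho-formylation of 14 (MgCl2, Et3N, paraformaldehyde, MeCN, reflux) should give 3-{7-(benzyloxy)-2-[4-(benzyloxy)phenyl]-5-methoxy-4-oxo-4H-chromen-6-yl}-6-ethoxy-2-hydroxy-4-methoxybenzaldehyde F6.
- Addition of lithium [4-(benzyloxy)phenyl]acetylide (from commercial 1-(benzyloxy)-4-ethynylbenzene and n-BuLi, 2.2 equiv, THF, −78 °C) should give the racemic propargylic alcohol 7-(benzyloxy)-2-[4-(benzyloxy)phenyl]-6-(3-{3-[4-(benzyloxy)phenyl]-1-hydroxyprop-2-yn-1-yl}-4-ethoxy-2-hydroxy-6-methoxyphenyl)-5-methoxy-4H-chromen-4-one F7.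
- MnO2 (CH2Cl2, rt) should oxidise F7 to the ynone 7-(benzyloxy)-2-[4-(benzyloxy)phenyl]-6-(3-{3-[4-(benzyloxy)phenyl]prop-2-ynoyl}-4-ethoxy-2-hydroxy-6-methoxyphenyl)-5-methoxy-4H-chromen-4-one F8.
- Amine-mediated 6-endo cyclisation of F8 (Et2NH, EtOH, reflux) should close ring C of unit 1 and give 19.

Step 4. Transmetalation of the zinc acetylide to the crowded arylpalladium iodide may be slow, so that reduction of the iodide or homocoupling of the acetylide takes over; formation of the acetylide from 5 in the presence of amine and methoxide may also be incomplete. The fallback makes the triple bond by elimination instead of cross-coupling; it sets out from 4 and comes back at 8.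
- Iodine–magnesium exchange on 4 (i-PrMgCl·LiCl, THF, −40 °C) and acylation with N,2-dimethoxy-N-methylacetamide should give 7-(benzyloxy)-2-[4-(benzyloxy)phenyl]-5-methoxy-6-(methoxyacetyl)-4H-chromen-4-one F9.
- O-Triflation of its enolate (KN(SiMe3)2, PhNTf2, THF, −78 °C) should give (Z)-1-{7-(benzyloxy)-2-[4-(benzyloxy)phenyl]-5-methoxy-4-oxo-4H-chromen-6-yl}-2-methoxyethenyl trifluoromethanesulfonate F10.
- Anti elimination of triflate from F10 (KOtBu, THF, −78 °C), the known conversion of α-alkoxy ketone enol triflates into alkynyl ethers, should give 8.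

**Further compounds**

F1 | step 5 | 1-(2-hydroxy-3-iodo-4,6-dimethoxyphenyl)ethan-1-one | CC(=O)c1c(O)c(I)c(OC)cc1OC
F2 | step 5 | (2E)-3-[4-(benzyloxy)phenyl]-1-(2-hydroxy-3-iodo-4,6-dimethoxyphenyl)prop-2-en-1-one | COc1cc(OC)c(C(=O)/C=C/c2ccc(OCc3ccccc3)cc2)c(O)c1I
F3 | step 5 | 2-[4-(benzyloxy)phenyl]-8-iodo-5,7-dimethoxy-4H-chromen-4-one | COc1cc(OC)c2c(=O)cc(-c3ccc(OCc4ccccc4)cc3)oc2c1I
F4 | step 5 | 2-[4-(benzyloxy)phenyl]-5,7-dimethoxy-8-(4,4,5,5-tetramethyl-1,3,2-dioxaborolan-2-yl)-4H-chromen-4-one | COc1cc(OC)c2c(=O)cc(-c3ccc(OCc4ccccc4)cc3)oc2c1B1OC(C)(C)C(C)(C)O1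
F5 | step 5 | 7-(benzyloxy)-2-[4-(benzyloxy)phenyl]-6-{2-[4-(benzyloxy)phenyl]-5,7-dimethoxy-4-oxo-4H-chromen-8-yl}-5-methoxy-4H-chromen-4-one | COc1cc(OC)c2c(=O)cc(-c3ccc(OCc4ccccc4)cc3)oc2c1-c1c(OCc2ccccc2)cc2oc(-c3ccc(OCc4ccccc4)cc3)cc(=O)c2c1OC
F6 | step 6 | 3-{7-(benzyloxy)-2-[4-(benzyloxy)phenyl]-5-methoxy-4-oxo-4H-chromen-6-yl}-6-ethoxy-2-hydroxy-4-methoxybenzaldehyde | CCOc1cc(OC)c(-c2c(OCc3ccccc3)cc3oc(-c4ccc(OCc5ccccc5)cc4)cc(=O)c3c2OC)c(O)c1C=O
F7 | step 6 | 7-(benzyloxy)-2-[4-(benzyloxy)phenyl]-6-(3-{3-[4-(benzyloxy)phenyl]-1-hydroxyprop-2-yn-1-yl}-4-ethoxy-2-hydroxy-6-methoxyphenyl)-5-methoxy-4H-chromen-4-one, racemic | CCOc1cc(OC)c(-c2c(OCc3ccccc3)cc3oc(-c4ccc(OCc5ccccc5)cc4)cc(=O)c3c2OC)c(O)c1C(O)C#Cc1ccc(OCc2ccccc2)cc1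
F8 | step 6 | 7-(benzyloxy)-2-[4-(benzyloxy)phenyl]-6-(3-{3-[4-(benzyloxy)phenyl]prop-2-ynoyl}-4-ethoxy-2-hydroxy-6-methoxyphenyl)-5-methoxy-4H-chromen-4-one | CCOc1cc(OC)c(-c2c(OCc3ccccc3)cc3oc(-c4ccc(OCc5ccccc5)cc4)cc(=O)c3c2OC)c(O)c1C(=O)C#Cc1ccc(OCc2ccccc2)cc1
F9 | step 4 | 7-(benzyloxy)-2-[4-(benzyloxy)phenyl]-5-methoxy-6-(methoxyacetyl)-4H-chromen-4-one | COCC(=O)c1c(OCc2ccccc2)cc2oc(-c3ccc(OCc4ccccc4)cc3)cc(=O)c2c1OC
F10 | step 4 | (Z)-1-{7-(benzyloxy)-2-[4-(benzyloxy)phenyl]-5-methoxy-4-oxo-4H-chromen-6-yl}-2-methoxyethenyl trifluoromethanesulfonate | CO/C=C(\OS(=O)(=O)C(F)(F)F)c1c(OCc2ccccc2)cc2oc(-c3ccc(OCc4ccccc4)cc3)cc(=O)c2c1OC
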